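**Strategy**

Everything rests on cutting ring C of the naphthoquinone at C4–C3, C2–C1 and C1–C8a into three pieces: a chromium methoxycarbene carried by ring B at C4a, one of its CO ligands, and ethynylboronic acid pinacol ester. Their Dötz benzannulation builds ring C in one operation as a 4-methoxy-1-naphthol with boron on C2. It exploits the oxygen pattern of ring C (O on C1, C2 and C4, C1 and C4 para) and the fact that C5 is already oxygenated, so C4a has one unsubstituted neighbour, C8a, for closure. The precursor is a 1,2,3,4-tetrasubstituted benzene: carbene carbon, C5 methoxy, C6 orsellinoyl ketone (dimethyl ether), C7 silyloxyethyl chain.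

Key step: step 8

Assumption: naphthalene locants are those of the target quinone (ring C = C1–C4, ring B = C5–C8, ring A = orsellinoyl ring); ArCO = 2,4-dimethoxy-6-methylbenzoyl, TBS = tert-butyldimethylsilyl, Bpin = 4,4,5,5-tetramethyl-1,3,2-dioxaborolan-2-yl; silyl ether 2 is taken as the purchasable form of but-3-yn-1-ol; alkoxides, phenoxides and carboxylates formed by simple proton transfer are written as the neutral compounds obtained on work-up.

**Route**

Step 1
Reactants: 1 2,4-dimethoxy-6-methylbenzaldehyde; 2 tert-butyl(but-3-yn-1-yloxy)dimethylsilane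
Product: 4 rac-5-(TBSO)-1-(2,4-dimethoxy-6-methylphenyl)pent-2-yn-1-ol, via lithium acetylide 3 (not isolated)
Conditions: n-BuLi, THF, −78 °C; then 1, −78 → 0 °C; H2O
Reagents that add atoms: none
Why: Acetylide addition to an aldehyde: the lithium acetylide adds 1,2 to the non-enolizable aryl aldehyde, and the carbinol centre it creates is racemic and irrelevant because step 2 oxidizes it.

Step 2
Reactants: 4 rac-5-(TBSO)-1-(2,4-dimethoxy-6-methylphenyl)pent-2-yn-1-ol
Product: 5 5-(TBSO)-1-(2,4-dimethoxy-6-methylphenyl)pent-2-yn-1-one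
Conditions: MnO2 (activated), CH2Cl2, rt
Reagents that add atoms: none
Why: MnO2 oxidation of an alcohol that is both benzylic and propargylic should give the ynone under neutral conditions that spare the silyl ether and do not isomerize the ynone.

Step 3
Reactants: 6 dimethyl ethylidenemalonate
Product: 8 methyl 2-[methoxy(trimethylsilyloxy)methylidene]but-3-enoate, via lithium dienolate 7 (not isolated)
Conditions: LiN(SiMe3)2, THF, −78 °C; then Me3SiCl, −78 °C → rt; pentane, filter, concentrate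
Reagents that add atoms: chlorotrimethylsilane, C[Si](C)(C)Cl
Why: Silyl ketene acetal formation: the hindered amide removes a γ-proton of the alkylidene malonate and the cross-conjugated dienolate is silylated on oxygen; the geometry of the ketene acetal is not controlled and is lost in step 4.

Step 4
Reactants: 5 5-(TBSO)-1-(2,4-dimethoxy-6-methylphenyl)pent-2-yn-1-one; 8 methyl 2-[methoxy(trimethylsilyloxy)methylidene]but-3-enoate
Product: 11 methyl 3-(ArCO)-4-[2-(TBSO)ethyl]-2-hydroxybenzoate, via cyclohexadiene cycloadduct 9 (not isolated), via aryl trimethylsilyl ether 10 (not isolated)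
Conditions: toluene, 110 °C (sealed); then MeOH, K2CO3 (cat.), rt
Reagents that add atoms: none
Why: Normal-demand Diels–Alder reaction of a 1,1-dioxygenated diene with an ynone: the nucleophilic CH2 terminus of 8 bonds to the β-carbon of 5, so the oxygen-bearing diene carbon lands next to the aroyl-bearing carbon; ketal 9 (one racemic centre, lost) aromatizes by 1,4-elimination of methanol, and methanolysis of silyl ether 10 frees the salicylate.

Step 5
Reactants: 11 methyl 3-(ArCO)-4-[2-(TBSO)ethyl]-2-hydroxybenzoate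
Product: 12 methyl 3-(ArCO)-4-[2-(TBSO)ethyl]-2-methoxybenzoate
Conditions: MeI, K2CO3, DMF, 40 °C
Reagents that add atoms: iodomethane, CI
Why: Williamson ether synthesis on a phenol acidified by two flanking carbonyl groups, which is the only acidic site in the molecule.

Step 6
Reactants: 12 methyl 3-(ArCO)-4-[2-(TBSO)ethyl]-2-methoxybenzoate
Product: 13 3-(ArCO)-4-[2-(TBSO)ethyl]-2-methoxybenzoic acid
Conditions: LiOH, THF/MeOH/H2O, 40 °C; then 1 M HCl to pH 4, 0 °C
Reagents that add atoms: lithium hydroxide, [Li+].[OH-]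
Why: Saponification of a benzoate with one free ortho position; the tetra-ortho-substituted diaryl ketone and the primary silyl ether should tolerate mild hydroxide and a brief cold acidification.

Step 7
Reactants: 13 3-(ArCO)-4-[2-(TBSO)ethyl]-2-methoxybenzoic acid; 14 hexacarbonylchromium, Cr(CO)6
Product: 18 pentacarbonyl{[3-(ArCO)-4-[2-(TBSO)ethyl]-2-methoxyphenyl](methoxy)methylidene}chromium, via acid chloride 15 (not isolated), via disodium pentacarbonylchromate 16 (not isolated), via sodium acylchromate 17 (not isolated)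
Conditions: Me2C=C(Cl)NMe2, CH2Cl2, 0 °C → rt, concentrate; separately Cr(CO)6, NaC10H8 (2 equiv), THF, −78 → 0 °C; add 15, −78 → 0 °C; then Me3OBF4, CH2Cl2, 0 °C
Reagents that add atoms: trimethyloxonium tetrafluoroborate, C[O+](C)C.F[B-](F)(F)F
Why: Acyl chloride route to Fischer carbene complexes: the α-chloroenamine makes the acid chloride without acid (silyl ether kept), the pentacarbonylchromate dianion is acylated far faster by 15 than it can attack the shielded diaryl ketone, and the acylmetalate is O-methylated by the oxonium salt.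

Step 8
Reactants: 18 pentacarbonyl{[3-(ArCO)-4-[2-(TBSO)ethyl]-2-methoxyphenyl](methoxy)methylidene}chromium; 19 2-ethynyl-4,4,5,5-tetramethyl-1,3,2-dioxaborolane
Product: 21 6-(ArCO)-7-[2-(TBSO)ethyl]-4,5-dimethoxy-2-(Bpin)naphthalen-1-ol, via tricarbonylchromium naphthol complex 20 (not isolated)
Conditions: 19 (1.5 equiv), THF (degassed), 50 °C; then air, EtOAc, rt
Reagents that add atoms: none
Why: Heating expels one CO from the zerovalent chromium carbene 18, the alkyne binds at the vacant site and inserts into the Cr=C bond so that carbene carbon C4 is joined to the unsubstituted alkyne carbon C3, and migratory insertion of a CO ligand then forms C2–C1 in a chromium-bound vinylketene. Ring C closes by a thermal 6π electrocyclization of this aryl vinylketene onto C8a (bond C1–C8a), and enolization of the resulting cyclohexadienone gives the 1-naphthol, held as the η6-Cr(CO)3 complex 20 until air sets it free. The closest known reaction is the Dötz benzannulation of aryl(methoxy)carbene chromium complexes with alkynes, which has been carried out with alkynylboronic pinacol esters. No stereocentre is formed. The step needs regioselective alkyne insertion, secured sterically because the pinacolboryl end is far larger than the C–H end and therefore sits next to the CO-derived carbon C1, which puts boron on C2; terminal alkynes are the most selective partners in this annulation. It also needs a single site of closure, secured because C5 already carries a methoxy group and C8a is the only unsubstituted position ortho to C4a.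

Step 9
Reactants: 21 6-(ArCO)-7-[2-(TBSO)ethyl]-4,5-dimethoxy-2-(Bpin)naphthalen-1-ol
Product: 22 6-(ArCO)-7-[2-(TBSO)ethyl]-1,4,5-trimethoxy-2-(Bpin)naphthalene
Conditions: MeI, K2CO3, DMF (degassed, argon), rt
Reagents that add atoms: iodomethane, CI
Why: Williamson ether synthesis on the naphthol under anhydrous, oxygen-free conditions that keep the aryl boronate intact; capping C1–OH before boron is oxidized avoids ever handling an air-sensitive naphthalene-1,2-diol.

Step 10
Reactants: 22 6-(ArCO)-7-[2-(TBSO)ethyl]-1,4,5-trimethoxy-2-(Bpin)naphthalene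
Product: 23 6-(ArCO)-7-[2-(TBSO)ethyl]-1,4,5-trimethoxynaphthalen-2-ol
Conditions: H2O2 (30% aq.), NaOH, THF, 0 °C
Reagents that add atoms: hydrogen peroxide, OO
Why: Oxidation of an aryl boronate: hydroperoxide adds to boron and the aryl group migrates from boron to oxygen, so the hydroxyl appears exactly at C2.

Step 11
Reactants: 23 6-(ArCO)-7-[2-(TBSO)ethyl]-1,4,5-trimethoxynaphthalen-2-ol
Product: 24 6-(ArCO)-7-[2-(TBSO)ethyl]-1,2,4,5-tetramethoxynaphthalene
Conditions: MeI, K2CO3, DMF, rt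
Reagents that add atoms: iodomethane, CI
Why: Williamson ether synthesis on the only free phenol, giving a ring C that is inert to the oxidations of the side chain.

Step 12
Reactants: 24 6-(ArCO)-7-[2-(TBSO)ethyl]-1,2,4,5-tetramethoxynaphthalene
Product: 25 6-(ArCO)-7-(2-hydroxyethyl)-1,2,4,5-tetramethoxynaphthalene
Conditions: Bu4NF, THF, 0 °C → rt
Reagents that add atoms: none
Why: Fluoride-induced cleavage of a primary silyl ether, driven by the Si–F bond; nothing else in the molecule is fluoride-labile.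

Step 13
Reactants: 25 6-(ArCO)-7-(2-hydroxyethyl)-1,2,4,5-tetramethoxynaphthalene
Product: 26 6-(ArCO)-1,2,4,5-tetramethoxy-7-(2-oxoethyl)naphthalene
Conditions: Dess–Martin periodinane, CH2Cl2, 0 °C → rt; used crude
Reagents that add atoms: none
Why: Dess–Martin oxidation of a primary alcohol stops at the aldehyde and does not touch aryl methyl ethers or the ketone; the enolizable arylacetaldehyde is used at once.

Step 14
Reactants: 27 2,2,6-trimethyl-4H-1,3-dioxin-4-one
Product: 29 [(2,2-dimethyl-6-methylidene-6H-1,3-dioxin-4-yl)oxy]trimethylsilane, via lithium dienolate 28 (not isolated)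
Conditions: LiN(iPr)2, THF, −78 °C; then Me3SiCl, −78 °C → rt
Reagents that add atoms: chlorotrimethylsilane, C[Si](C)(C)Cl
Why: Silyl dienol ether formation: kinetic deprotonation of the C6 methyl group gives the vinylogous enolate, which is silylated on oxygen.

Step 15
Reactants: 26 6-(ArCO)-1,2,4,5-tetramethoxy-7-(2-oxoethyl)naphthalene; 29 [(2,2-dimethyl-6-methylidene-6H-1,3-dioxin-4-yl)oxy]trimethylsilane
Product: 30 rac-6-(ArCO)-7-[3-(2,2-dimethyl-4-oxo-4H-1,3-dioxin-6-yl)-2-hydroxypropyl]-1,2,4,5-tetramethoxynaphthalene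
Conditions: BF3·OEt2, CH2Cl2, −78 °C; aq. NaHCO3
Reagents that add atoms: none
Why: Vinylogous Mukaiyama aldol reaction: the silyl dienol ether attacks the Lewis-acid-activated aldehyde through its exocyclic γ-carbon without any base that could enolize the arylacetaldehyde; the new carbinol centre is racemic and is removed in step 16.

Step 16
Reactants: 30 rac-6-(ArCO)-7-[3-(2,2-dimethyl-4-oxo-4H-1,3-dioxin-6-yl)-2-hydroxypropyl]-1,2,4,5-tetramethoxynaphthalene
Product: 31 6-(ArCO)-7-[3-(2,2-dimethyl-4-oxo-4H-1,3-dioxin-6-yl)-2-oxopropyl]-1,2,4,5-tetramethoxynaphthalene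
Conditions: Dess–Martin periodinane, CH2Cl2, rt
Reagents that add atoms: none
Why: Dess–Martin oxidation of a secondary alcohol to the β-keto dioxinone under neutral conditions in which the dioxinone does not fragment.

Step 17
Reactants: 31 6-(ArCO)-7-[3-(2,2-dimethyl-4-oxo-4H-1,3-dioxin-6-yl)-2-oxopropyl]-1,2,4,5-tetramethoxynaphthalene
Product: 33 6-(ArCO)-7-[(4-hydroxy-2-oxo-2H-pyran-6-yl)methyl]-1,2,4,5-tetramethoxynaphthalene, via acylketene 32 (not isolated)
Conditions: toluene, 110 °C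
Reagents that add atoms: none
Why: Retro-hetero-Diels–Alder fragmentation of the dioxinone releases acetone and an acylketene, which is captured by the enol oxygen of the neighbouring ketone to close the 4-hydroxy-2-pyranone; no base is present that could drive aldol condensation onto the diaryl ketone.

Step 18
Reactants: 33 6-(ArCO)-7-[(4-hydroxy-2-oxo-2H-pyran-6-yl)methyl]-1,2,4,5-tetramethoxynaphthalene
Product: 35 6-(2,4-dihydroxy-6-methylbenzoyl)-2,5-dihydroxy-7-[(4-hydroxy-2-oxo-2H-pyran-6-yl)methyl]naphthalene-1,4-dione (CNP0158797.0), via hexahydroxy leuco compound 34 (not isolated)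
Conditions: BBr3 (excess), CH2Cl2, −78 °C → rt; H2O; then air, EtOAc/aq. phosphate buffer (pH 7), rt; acidify
Reagents that add atoms: none
Why: Lewis-acid cleavage of all six aryl methyl ethers by BBr3 (bromide attacks the methyl group of each boron-bound ether), followed by autoxidation of the naphthalene-1,2,4-triol ring, which air converts spontaneously into the 2-hydroxy-1,4-naphthoquinone, the only stable tautomer of that oxidation level.

**Compound list**

1 | 2,4-dimethoxy-6-methylbenzaldehyde | Cc1cc(OC)cc(OC)c1C=O | starting material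
2 | tert-butyl(but-3-yn-1-yloxy)dimethylsilane | C#CCCO[Si](C)(C)C(C)(C)C | starting material
3 | [4-(TBSO)but-1-yn-1-yl]lithium | [Li]C#CCCO[Si](C)(C)C(C)(C)C | intermediate
4 | rac-5-(TBSO)-1-(2,4-dimethoxy-6-methylphenyl)pent-2-yn-1-ol | Cc1cc(OC)cc(OC)c1C(O)C#CCCO[Si](C)(C)C(C)(C)C | intermediate
5 | 5-(TBSO)-1-(2,4-dimethoxy-6-methylphenyl)pent-2-yn-1-one | Cc1cc(OC)cc(OC)c1C(=O)C#CCCO[Si](C)(C)C(C)(C)C | intermediate
6 | dimethyl ethylidenemalonate | CC=C(C(=O)OC)C(=O)OC | starting material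
7 | lithium 1-methoxy-2-(methoxycarbonyl)buta-1,3-dien-1-olate | [Li+].[O-]C(OC)=C(C=C)C(=O)OC | intermediate
8 | methyl 2-[methoxy(trimethylsilyloxy)methylidene]but-3-enoate (E/Z not defined) | C=CC(C(=O)OC)=C(OC)O[Si](C)(C)C | intermediate
9 | methyl 5-(ArCO)-4-[2-(TBSO)ethyl]-6-methoxy-6-(trimethylsilyloxy)cyclohexa-1,4-diene-1-carboxylate (racemic) | COC(=O)C1=CCC(CCO[Si](C)(C)C(C)(C)C)=C(C(=O)c2c(C)cc(OC)cc2OC)C1(OC)O[Si](C)(C)C | intermediate
10 | methyl 3-(ArCO)-4-[2-(TBSO)ethyl]-2-(trimethylsilyloxy)benzoate | COC(=O)c1ccc(CCO[Si](C)(C)C(C)(C)C)c(C(=O)c2c(C)cc(OC)cc2OC)c1O[Si](C)(C)C | intermediate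
11 | methyl 3-(ArCO)-4-[2-(TBSO)ethyl]-2-hydroxybenzoate | COC(=O)c1ccc(CCO[Si](C)(C)C(C)(C)C)c(C(=O)c2c(C)cc(OC)cc2OC)c1O | intermediate
12 | methyl 3-(ArCO)-4-[2-(TBSO)ethyl]-2-methoxybenzoate | COC(=O)c1ccc(CCO[Si](C)(C)C(C)(C)C)c(C(=O)c2c(C)cc(OC)cc2OC)c1OC | intermediate
13 | 3-(ArCO)-4-[2-(TBSO)ethyl]-2-methoxybenzoic acid | OC(=O)c1ccc(CCO[Si](C)(C)C(C)(C)C)c(C(=O)c2c(C)cc(OC)cc2OC)c1OC | intermediate
14 | hexacarbonylchromium, Cr(CO)6 | O=C=[Cr](=C=O)(=C=O)(=C=O)(=C=O)=C=O | starting material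
15 | 3-(ArCO)-4-[2-(TBSO)ethyl]-2-methoxybenzoyl chloride | ClC(=O)c1ccc(CCO[Si](C)(C)C(C)(C)C)c(C(=O)c2c(C)cc(OC)cc2OC)c1OC | intermediate
16 | disodium pentacarbonylchromate, Na2Cr(CO)5 | [Na+].[Na+].O=C=[Cr-2](=C=O)(=C=O)(=C=O)=C=O | intermediate
17 | sodium pentacarbonyl{3-(ArCO)-4-[2-(TBSO)ethyl]-2-methoxybenzoyl}chromate | [Na+].O=C(c1ccc(CCO[Si](C)(C)C(C)(C)C)c(C(=O)c2c(C)cc(OC)cc2OC)c1OC)[Cr-](=C=O)(=C=O)(=C=O)(=C=O)=C=O | intermediate
18 | pentacarbonyl{[3-(ArCO)-4-[2-(TBSO)ethyl]-2-methoxyphenyl](methoxy)methylidene}chromium | COC(=[Cr](=C=O)(=C=O)(=C=O)(=C=O)=C=O)c1ccc(CCO[Si](C)(C)C(C)(C)C)c(C(=O)c2c(C)cc(OC)cc2OC)c1OC | intermediate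
19 | 2-ethynyl-4,4,5,5-tetramethyl-1,3,2-dioxaborolane | C#CB1OC(C)(C)C(C)(C)O1 | starting material
20 | tricarbonyl(η6-naphthol 21)chromium, complexed at the new ring, written as its two components | COc1cc(B2OC(C)(C)C(C)(C)O2)c(O)c2cc(CCO[Si](C)(C)C(C)(C)C)c(C(=O)c3c(C)cc(OC)cc3OC)c(OC)c12.O=C=[Cr](=C=O)=C=O | intermediate
21 | 6-(ArCO)-7-[2-(TBSO)ethyl]-4,5-dimethoxy-2-(Bpin)naphthalen-1-ol | COc1cc(B2OC(C)(C)C(C)(C)O2)c(O)c2cc(CCO[Si](C)(C)C(C)(C)C)c(C(=O)c3c(C)cc(OC)cc3OC)c(OC)c12 | intermediate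
22 | 6-(ArCO)-7-[2-(TBSO)ethyl]-1,4,5-trimethoxy-2-(Bpin)naphthalene | COc1cc(B2OC(C)(C)C(C)(C)O2)c(OC)c2cc(CCO[Si](C)(C)C(C)(C)C)c(C(=O)c3c(C)cc(OC)cc3OC)c(OC)c12 | intermediate
23 | 6-(ArCO)-7-[2-(TBSO)ethyl]-1,4,5-trimethoxynaphthalen-2-ol | COc1cc(O)c(OC)c2cc(CCO[Si](C)(C)C(C)(C)C)c(C(=O)c3c(C)cc(OC)cc3OC)c(OC)c12 | intermediate
24 | 6-(ArCO)-7-[2-(TBSO)ethyl]-1,2,4,5-tetramethoxynaphthalene | COc1cc(OC)c(OC)c2cc(CCO[Si](C)(C)C(C)(C)C)c(C(=O)c3c(C)cc(OC)cc3OC)c(OC)c12 | intermediate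
25 | 6-(ArCO)-7-(2-hydroxyethyl)-1,2,4,5-tetramethoxynaphthalene | COc1cc(OC)c(OC)c2cc(CCO)c(C(=O)c3c(C)cc(OC)cc3OC)c(OC)c12 | intermediate
26 | 6-(ArCO)-1,2,4,5-tetramethoxy-7-(2-oxoethyl)naphthalene | COc1cc(OC)c(OC)c2cc(CC=O)c(C(=O)c3c(C)cc(OC)cc3OC)c(OC)c12 | intermediate
27 | 2,2,6-trimethyl-4H-1,3-dioxin-4-one | CC1=CC(=O)OC(C)(C)O1 | starting material
28 | lithium 2,2-dimethyl-6-methylidene-6H-1,3-dioxin-4-olate | [Li+].[O-]C1=CC(=C)OC(C)(C)O1 | intermediate
29 | [(2,2-dimethyl-6-methylidene-6H-1,3-dioxin-4-yl)oxy]trimethylsilane | C=C1C=C(O[Si](C)(C)C)OC(C)(C)O1 | intermediate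
30 | rac-6-(ArCO)-7-[3-(2,2-dimethyl-4-oxo-4H-1,3-dioxin-6-yl)-2-hydroxypropyl]-1,2,4,5-tetramethoxynaphthalene | COc1cc(OC)c(OC)c2cc(CC(O)CC3=CC(=O)OC(C)(C)O3)c(C(=O)c4c(C)cc(OC)cc4OC)c(OC)c12 | intermediate
31 | 6-(ArCO)-7-[3-(2,2-dimethyl-4-oxo-4H-1,3-dioxin-6-yl)-2-oxopropyl]-1,2,4,5-tetramethoxynaphthalene | COc1cc(OC)c(OC)c2cc(CC(=O)CC3=CC(=O)OC(C)(C)O3)c(C(=O)c4c(C)cc(OC)cc4OC)c(OC)c12 | intermediate
32 | 6-(ArCO)-1,2,4,5-tetramethoxy-7-(2,4,6-trioxohex-5-en-1-yl)naphthalene (acylketene) | COc1cc(OC)c(OC)c2cc(CC(=O)CC(=O)C=C=O)c(C(=O)c4c(C)cc(OC)cc4OC)c(OC)c12 | intermediate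
33 | 6-(ArCO)-7-[(4-hydroxy-2-oxo-2H-pyran-6-yl)methyl]-1,2,4,5-tetramethoxynaphthalene | COc1cc(OC)c(OC)c2cc(Cc3cc(O)cc(=O)o3)c(C(=O)c4c(C)cc(OC)cc4OC)c(OC)c12 | intermediate
34 | 6-(2,4-dihydroxy-6-methylbenzoyl)-7-[(4-hydroxy-2-oxo-2H-pyran-6-yl)methyl]naphthalene-1,2,4,5-tetrol | Oc1cc(O)c(O)c2cc(Cc3cc(O)cc(=O)o3)c(C(=O)c4c(C)cc(O)cc4O)c(O)c12 | intermediate
35 | 6-(2,4-dihydroxy-6-methylbenzoyl)-2,5-dihydroxy-7-[(4-hydroxy-2-oxo-2H-pyran-6-yl)methyl]naphthalene-1,4-dione (CNP0158797.0) | Cc1cc(O)cc(O)c1C(=O)c1c(Cc2cc(O)cc(=O)o2)cc2c(c1O)C(=O)C=C(O)C2=O | target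

**Step count and risk**

Total steps: 18. Longest linear sequence: 16 steps (1, 2, 4–13, 15–18, from aldehyde 1); steps 3 and 14 are one-step side branches.

Steps most likely to fail:

1. Step 8 (benzannulation). The ethynylboronate may be lost to protodeboronation or oligomerization before it inserts, annulation may proceed without CO incorporation, or insertion may occur in the reverse sense. The fallback sets out from 18 and returns at 23, bringing in the C2 oxygen through a formyl group instead of boron. Carbene complex 18 would be annulated under the same conditions with commercial 3,3-diethoxyprop-1-yne, a robust terminal alkyne for this reaction, to give 6-(ArCO)-7-[2-(TBSO)ethyl]-2-(diethoxymethyl)-4,5-dimethoxynaphthalen-1-ol F1. O-Methylation (MeI, K2CO3, DMF) would give the acetal 6-(ArCO)-7-[2-(TBSO)ethyl]-2-(diethoxymethyl)-1,4,5-trimethoxynaphthalene F2, and hydrolysis with pyridinium p-toluenesulfonate in wet acetone the aldehyde 6-(ArCO)-7-[2-(TBSO)ethyl]-1,4,5-trimethoxynaphthalene-2-carbaldehyde F3. Baeyer–Villiger oxidation with mCPBA, in which the electron-rich aryl group migrates, would give 6-(ArCO)-7-[2-(TBSO)ethyl]-1,4,5-trimethoxynaphthalen-2-yl formate F4, and methanolysis (K2CO3, MeOH) would deliver naphthol 23.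

2. Step 4 (Diels–Alder aromatization). Cycloaddition of the ester-attenuated diene with a β-substituted ynone may be slow enough that the diene is consumed by desilylation or polymerization. The fallback sets out from 5 and returns at 13, leaving the ester out of the diene and installing the carboxyl carbon afterwards. Ynone 5 would be heated with the more nucleophilic 1-methoxy-1-(trimethylsilyloxy)buta-1,3-diene F5 (from methyl crotonate, LiN(iPr)2, Me3SiCl); loss of methanol and desilylation would give (2,4-dimethoxy-6-methylphenyl){2-hydroxy-6-[2-(TBSO)ethyl]phenyl}methanone F6, with the same orientation as in step 4. Magnesium-phenoxide ortho-formylation (MgCl2, Et3N, paraformaldehyde, MeCN, reflux), for which only one ortho position is open, would give 3-(ArCO)-4-[2-(TBSO)ethyl]-2-hydroxybenzaldehyde F7. O-Methylation (MeI, K2CO3) to 3-(ArCO)-4-[2-(TBSO)ethyl]-2-methoxybenzaldehyde F8 and Pinnick oxidation (NaClO2, NaH2PO4, 2-methylbut-2-ene, t-BuOH/H2O) would give acid 13.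

3. Step 18 (global demethylation and aerial oxidation). Cleavage of six ethers in one flask may be uneven, and the very electron-rich polyphenol may be oxidized uncontrollably. The fallback sets out from 30 and returns at 35; ring C is unmasked oxidatively before the pyranone exists, so the last step has four ethers to cleave and needs no air oxidation. Aldol 30 would be oxidized with (NH4)2Ce(NO3)6 in aqueous MeCN at 0 °C (the dioxinone, unlike a free hydroxypyranone, is not an enolized 1,3-dicarbonyl) to give rac-6-(ArCO)-7-[3-(2,2-dimethyl-4-oxo-4H-1,3-dioxin-6-yl)-2-hydroxypropyl]-2,5-dimethoxynaphthalene-1,4-dione F9. Dess–Martin oxidation would give 6-(ArCO)-7-[3-(2,2-dimethyl-4-oxo-4H-1,3-dioxin-6-yl)-2-oxopropyl]-2,5-dimethoxynaphthalene-1,4-dione F10, and thermolysis in toluene at 110 °C would give 6-(ArCO)-7-[(4-hydroxy-2-oxo-2H-pyran-6-yl)methyl]-2,5-dimethoxynaphthalene-1,4-dione F11. BBr3 in CH2Cl2 would then cleave the vinylogous ester at C2, the C5 ether and the two ring A ethers to give 35.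

**Further compounds**

F1 | step 8 | 6-(ArCO)-7-[2-(TBSO)ethyl]-2-(diethoxymethyl)-4,5-dimethoxynaphthalen-1-ol | COc1cc(C(OCC)OCC)c(O)c2cc(CCO[Si](C)(C)C(C)(C)C)c(C(=O)c3c(C)cc(OC)cc3OC)c(OC)c12
F2 | step 8 | 6-(ArCO)-7-[2-(TBSO)ethyl]-2-(diethoxymethyl)-1,4,5-trimethoxynaphthalene | COc1cc(C(OCC)OCC)c(OC)c2cc(CCO[Si](C)(C)C(C)(C)C)c(C(=O)c3c(C)cc(OC)cc3OC)c(OC)c12
F3 | step 8 | 6-(ArCO)-7-[2-(TBSO)ethyl]-1,4,5-trimethoxynaphthalene-2-carbaldehyde | COc1cc(C=O)c(OC)c2cc(CCO[Si](C)(C)C(C)(C)C)c(C(=O)c3c(C)cc(OC)cc3OC)c(OC)c12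
F4 | step 8 | 6-(ArCO)-7-[2-(TBSO)ethyl]-1,4,5-trimethoxynaphthalen-2-yl formate | COc1cc(OC=O)c(OC)c2cc(CCO[Si](C)(C)C(C)(C)C)c(C(=O)c3c(C)cc(OC)cc3OC)c(OC)c12
F5 | step 4 | 1-methoxy-1-(trimethylsilyloxy)buta-1,3-diene | C=CC=C(OC)O[Si](C)(C)C
F6 | step 4 | (2,4-dimethoxy-6-methylphenyl){2-hydroxy-6-[2-(TBSO)ethyl]phenyl}methanone | Cc1cc(OC)cc(OC)c1C(=O)c1c(O)cccc1CCO[Si](C)(C)C(C)(C)C
F7 | step 4 | 3-(ArCO)-4-[2-(TBSO)ethyl]-2-hydroxybenzaldehyde | Cc1cc(OC)cc(OC)c1C(=O)c1c(O)c(C=O)ccc1CCO[Si](C)(C)C(C)(C)C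
F8 | step 4 | 3-(ArCO)-4-[2-(TBSO)ethyl]-2-methoxybenzaldehyde | Cc1cc(OC)cc(OC)c1C(=O)c1c(OC)c(C=O)ccc1CCO[Si](C)(C)C(C)(C)C
F9 | step 18 | rac-6-(ArCO)-7-[3-(2,2-dimethyl-4-oxo-4H-1,3-dioxin-6-yl)-2-hydroxypropyl]-2,5-dimethoxynaphthalene-1,4-dione | COC1=CC(=O)c2c(OC)c(C(=O)c3c(C)cc(OC)cc3OC)c(CC(O)CC4=CC(=O)OC(C)(C)O4)cc2C1=O
F10 | step 18 | 6-(ArCO)-7-[3-(2,2-dimethyl-4-oxo-4H-1,3-dioxin-6-yl)-2-oxopropyl]-2,5-dimethoxynaphthalene-1,4-dione | COC1=CC(=O)c2c(OC)c(C(=O)c3c(C)cc(OC)cc3OC)c(CC(=O)CC4=CC(=O)OC(C)(C)O4)cc2C1=O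
F11 | step 18 | 6-(ArCO)-7-[(4-hydroxy-2-oxo-2H-pyran-6-yl)methyl]-2,5-dimethoxynaphthalene-1,4-dione | COC1=CC(=O)c2c(OC)c(C(=O)c3c(C)cc(OC)cc3OC)c(Cc3cc(O)cc(=O)o3)cc2C1=O
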